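**Retrosynthetic overview**
1. Target ⇒ meso dimethyl 2,3-bis(3-geranyl-5-hydroxy-2-methoxyphenyl)succinate, by oxidising both para-methoxyphenol rings to quinones (geranyl = (2E)-3,7-dimethylocta-2,6-dien-1-yl).
2. Both aryl–Cα bonds are cut at once and the central C2–C3 bond is bought intact in dimethyl succinate. The succinate bis(silyl ketene acetal) adds twice to a quinone monoketal, which acts as an aryl-cation equivalent: the normally nucleophilic hydroquinone ring carbon reacts as the electrophile towards the normally nucleophilic ester α-carbon.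
3. Quinone monoketal ⇒ 3-geranyl-4-methoxyphenol (PhI(OAc)2, MeOH) ⇒ 3-bromo-4-methoxyphenol + geranyl bromide.
4. Ring order: no ring is built. Both six-membered rings come from the bromophenol, are dearomatised, are re-aromatised together after the C–C bond formation, and are oxidised to the quinones together in the last step.

Assumption: the two stereocentres carry identical substituents with opposite descriptors (2S,3R), so the target is the achiral meso diastereomer; "single enantiomer" is read as "this single meso stereoisomer".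

**Step 1**
Reactants: 1 3-bromo-4-methoxyphenol; 2 geranyl bromide ((2E)-1-bromo-3,7-dimethylocta-2,6-diene)
Product: 4 3-[(2E)-3,7-dimethylocta-2,6-dien-1-yl]-4-methoxyphenol, via aryllithium phenolate 3 (not isolated)
Conditions: n-BuLi (2.1 equiv), THF, −78 → −20 °C; CuBr·SMe2 (10 mol%); 2, −78 → 0 °C
Reagents that add atoms: none
Why: Bromine–lithium exchange on the lithium phenolate gives an aryllithium that, under copper catalysis, displaces bromide at the primary carbon of geranyl bromide (SN2-type allylic substitution), so the E-olefin is kept, no stereocentre is formed, and the phenolate oxygen is not alkylated at low temperature.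

**Step 2**
Reactants: 4 3-[(2E)-3,7-dimethylocta-2,6-dien-1-yl]-4-methoxyphenol
Product: 5 3-[(2E)-3,7-dimethylocta-2,6-dien-1-yl]-4,4-dimethoxycyclohexa-2,5-dien-1-one
Conditions: PhI(OAc)2 (1.1 equiv), MeOH, 0 °C
Reagents that add atoms: methanol, CO
Why: Oxidative dearomatisation of a para-methoxyphenol by the trivalent iodine reagent, with methanol captured at the methoxy-bearing carbon, gives the quinone monoketal (a standard phenol-to-quinone-monoketal oxidation); it is much faster than any reaction of the isolated trisubstituted alkenes and forms no stereocentre.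

**Step 3**
Reactants: 6 dimethyl succinate
Product: 8 1,4-dimethoxy-1,4-bis(trimethylsilyloxy)buta-1,3-diene, via dilithium bis-enolate 7 (not isolated)
Conditions: LiN(iPr)2 (2.2 equiv), THF, −78 °C; Me3SiCl (2.5 equiv), −78 °C → rt; distil
Reagents that add atoms: chlorotrimethylsilane, C[Si](C)(C)Cl
Why: Twofold ester deprotonation followed by O-silylation (bis silyl ketene acetal formation) turns the succinate into a neutral, distillable equivalent of its 2,3-dianion; no stereocentre is formed.

**Step 4**
Reactants: 5 3-[(2E)-3,7-dimethylocta-2,6-dien-1-yl]-4,4-dimethoxycyclohexa-2,5-dien-1-one (2.2 equiv); 8 1,4-dimethoxy-1,4-bis(trimethylsilyloxy)buta-1,3-diene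
Product: 11 dimethyl (2R,3S)-2,3-bis{3-[(2E)-3,7-dimethylocta-2,6-dien-1-yl]-5-hydroxy-2-methoxyphenyl}butanedioate (meso), via twofold Michael adduct 9 (not isolated), via unequilibrated diester 10 (not isolated)
Conditions: MeCN, 50 °C; camphorsulfonic acid (5 mol%), MeOH, 0 °C → rt; NaOMe (4 equiv), MeOH, 50 °C, Ar; AcOH; meso isomer crystallised
Reagents that add atoms: none
Why: Proposed new method: a twofold thermal Mukaiyama–Michael addition in which each α-carbon of 8 attacks C5 of one molecule of 5 (the only unsubstituted β-carbon next to the ketal carbon, C3 being blocked by the geranyl group), after which acid expels methanol and re-aromatises both rings, so the quinone monoketal serves as an aryl-cation equivalent and joins a hydroquinone ring carbon to an ester α-carbon, two positions that are both nucleophilic in their normal state; the closest known reaction type is the conjugate addition of silyl ketene acetals and stabilised carbanions to quinone monoketals followed by aromatisation, together with the use of this bis(silyl ketene acetal) as a succinate 2,3-dianion equivalent; the two α-stereocentres form unselectively and are then set by NaOMe equilibration of these epimerisable centres towards the centrosymmetric meso diester, expected (not known) to be favoured, which is crystallised while the mother liquor is re-equilibrated.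

**Step 5**
Reactants: 11 dimethyl (2R,3S)-2,3-bis{3-[(2E)-3,7-dimethylocta-2,6-dien-1-yl]-5-hydroxy-2-methoxyphenyl}butanedioate
Product: 12 dimethyl (2R,3S)-2,3-bis{5-[(2E)-3,7-dimethylocta-2,6-dien-1-yl]-3,6-dioxocyclohexa-1,4-dien-1-yl}butanedioate (meso, target)
Conditions: PhI(OAc)2 (2.2 equiv), MeCN/H2O 2:1, 0 °C, dark
Reagents that add atoms: water, O
Why: Two-electron oxidation of each para-methoxyphenol ring by the trivalent iodine reagent gives a cation that water captures at the methoxy-bearing carbon, and the hemiketal loses methanol to give the quinone (oxidative demethylation of a hydroquinone monomethyl ether); the weakly acidic medium at 0 °C does not enolise the α-centres, so the meso configuration from step 4 is carried through.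

**Compound list**
1 | 3-bromo-4-methoxyphenol | COc1ccc(O)cc1Br | starting material
2 | geranyl bromide, (2E)-1-bromo-3,7-dimethylocta-2,6-diene | BrC/C=C(\C)CCC=C(C)C | starting material
3 | lithium 3-lithio-4-methoxyphenolate | COc1ccc(O[Li])cc1[Li] | intermediate
4 | 3-[(2E)-3,7-dimethylocta-2,6-dien-1-yl]-4-methoxyphenol | COc1ccc(O)cc1C/C=C(\C)CCC=C(C)C | intermediate
5 | 3-[(2E)-3,7-dimethylocta-2,6-dien-1-yl]-4,4-dimethoxycyclohexa-2,5-dien-1-one | COC1(OC)C=CC(=O)C=C1C/C=C(\C)CCC=C(C)C | intermediate
6 | dimethyl succinate (dimethyl butanedioate) | COC(=O)CCC(=O)OC | starting material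
7 | dilithium 1,4-dimethoxybuta-1,3-diene-1,4-bis(olate) | COC(O[Li])=CC=C(OC)O[Li] | intermediate
8 | 1,4-dimethoxy-1,4-bis(trimethylsilyloxy)buta-1,3-diene (double-bond isomers not separated) | COC(O[Si](C)(C)C)=CC=C(OC)O[Si](C)(C)C | intermediate
9 | dimethyl 2,3-bis{5-[(2E)-3,7-dimethylocta-2,6-dien-1-yl]-6,6-dimethoxy-3-(trimethylsilyloxy)cyclohexa-2,4-dien-1-yl}butanedioate (diastereomer mixture) | COC(=O)C(C1C=C(O[Si](C)(C)C)C=C(C/C=C(\C)CCC=C(C)C)C1(OC)OC)C(C(=O)OC)C1C=C(O[Si](C)(C)C)C=C(C/C=C(\C)CCC=C(C)C)C1(OC)OC | intermediate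
10 | dimethyl 2,3-bis{3-[(2E)-3,7-dimethylocta-2,6-dien-1-yl]-5-hydroxy-2-methoxyphenyl}butanedioate (dl/meso mixture) | COC(=O)C(c1cc(O)cc(C/C=C(\C)CCC=C(C)C)c1OC)C(C(=O)OC)c1cc(O)cc(C/C=C(\C)CCC=C(C)C)c1OC | intermediate
11 | dimethyl (2R,3S)-2,3-bis{3-[(2E)-3,7-dimethylocta-2,6-dien-1-yl]-5-hydroxy-2-methoxyphenyl}butanedioate (meso) | COC(=O)[C@H](c1cc(O)cc(C/C=C(\C)CCC=C(C)C)c1OC)[C@@H](C(=O)OC)c1cc(O)cc(C/C=C(\C)CCC=C(C)C)c1OC | intermediate
12 | dimethyl (2R,3S)-2,3-bis{5-[(2E)-3,7-dimethylocta-2,6-dien-1-yl]-3,6-dioxocyclohexa-1,4-dien-1-yl}butanedioate (meso) | COC(=O)[C@H](C1=CC(=O)C=C(C/C=C(\C)CCC=C(C)C)C1=O)[C@@H](C(=O)OC)C1=CC(=O)C=C(C/C=C(\C)CCC=C(C)C)C1=O | target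

**Step count and risk**
Total steps: 5. Longest linear sequence: 4 (1 → 4 → 5 → 11 → 12); step 3 is a one-step side branch.

Most likely to fail, in order:

Step 4. The second conjugate addition has to form a bond between two congested carbons, each next to a ketal carbon, and may stall at the mono-adduct; 5 mol% tetrabutylammonium difluorotriphenylsilicate is the first adjustment. The fallback sets out from 5 and comes back at 11. It makes the two aryl–C bonds one ring at a time and the central bond by oxidative enolate coupling. Mukaiyama–Michael addition of commercial 1-(tert-butyldimethylsilyloxy)-1-methoxyethene to 5 (MeCN, 50 °C) gives methyl 2-{3-(tert-butyldimethylsilyloxy)-5-geranyl-6,6-dimethoxycyclohexa-2,4-dien-1-yl}acetate F1. Camphorsulfonic acid in MeOH aromatises it to methyl 2-(3-geranyl-5-hydroxy-2-methoxyphenyl)acetate F2. Silylation (t-BuMe2SiCl, imidazole) gives methyl 2-[5-(tert-butyldimethylsilyloxy)-3-geranyl-2-methoxyphenyl]acetate F3. Its lithium enolate (LiN(iPr)2, THF, −78 °C) is dimerised with I2 (0.5 equiv) to dimethyl 2,3-bis[5-(tert-butyldimethylsilyloxy)-3-geranyl-2-methoxyphenyl]butanedioate F4 (dl/meso). NaOMe in MeOH at 50 °C then cleaves the phenolic silyl ethers and equilibrates the α-centres, giving 11.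

Step 1. Exchange on the phenolate dianion may be slow, and O-alkylation or attack at the tertiary allylic carbon may compete. The fallback sets out from 1 and comes back at 4. The phenol is masked (t-BuMe2SiCl, imidazole) as (3-bromo-4-methoxyphenoxy)(tert-butyl)dimethylsilane F5. The mono-anion route (n-BuLi, THF, −78 °C; CuBr·SMe2; 2) gives tert-butyl(3-geranyl-4-methoxyphenoxy)dimethylsilane F6. Bu4NF in THF releases 4.

Step 5. The bis-quinone has acidic, epimerisable α-hydrogens and is light- and base-sensitive, so it may erode in the aqueous oxidising medium or on silica. The fallback sets out from 11 and comes back at 12. It separates oxidation from carbonyl release. PhI(OAc)2 in anhydrous MeOH at 0 °C gives the isolable bis(quinone monoketal) dimethyl (2R,3S)-2,3-bis{5-geranyl-6,6-dimethoxy-3-oxocyclohexa-1,4-dien-1-yl}butanedioate F7. This is purified and then hydrolysed without oxidant (aqueous oxalic acid on silica, CH2Cl2, 0 °C) to 12.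

**Further compounds**
F1 | step 4 | methyl 2-{3-(tert-butyldimethylsilyloxy)-5-[(2E)-3,7-dimethylocta-2,6-dien-1-yl]-6,6-dimethoxycyclohexa-2,4-dien-1-yl}acetate | COC(=O)CC1C=C(O[Si](C)(C)C(C)(C)C)C=C(C/C=C(\C)CCC=C(C)C)C1(OC)OC
F2 | step 4 | methyl 2-{3-[(2E)-3,7-dimethylocta-2,6-dien-1-yl]-5-hydroxy-2-methoxyphenyl}acetate | COC(=O)Cc1cc(O)cc(C/C=C(\C)CCC=C(C)C)c1OC
F3 | step 4 | methyl 2-{5-(tert-butyldimethylsilyloxy)-3-[(2E)-3,7-dimethylocta-2,6-dien-1-yl]-2-methoxyphenyl}acetate | COC(=O)Cc1cc(O[Si](C)(C)C(C)(C)C)cc(C/C=C(\C)CCC=C(C)C)c1OC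
F4 | step 4 | dimethyl 2,3-bis{5-(tert-butyldimethylsilyloxy)-3-[(2E)-3,7-dimethylocta-2,6-dien-1-yl]-2-methoxyphenyl}butanedioate (dl/meso mixture) | COC(=O)C(c1cc(O[Si](C)(C)C(C)(C)C)cc(C/C=C(\C)CCC=C(C)C)c1OC)C(C(=O)OC)c1cc(O[Si](C)(C)C(C)(C)C)cc(C/C=C(\C)CCC=C(C)C)c1OC
F5 | step 1 | (3-bromo-4-methoxyphenoxy)(tert-butyl)dimethylsilane | COc1ccc(O[Si](C)(C)C(C)(C)C)cc1Br
F6 | step 1 | tert-butyl{3-[(2E)-3,7-dimethylocta-2,6-dien-1-yl]-4-methoxyphenoxy}dimethylsilane | COc1ccc(O[Si](C)(C)C(C)(C)C)cc1C/C=C(\C)CCC=C(C)C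
F7 | step 5 | dimethyl (2R,3S)-2,3-bis{5-[(2E)-3,7-dimethylocta-2,6-dien-1-yl]-6,6-dimethoxy-3-oxocyclohexa-1,4-dien-1-yl}butanedioate (meso) | COC(=O)[C@H](C1=CC(=O)C=C(C/C=C(\C)CCC=C(C)C)C1(OC)OC)[C@@H](C(=O)OC)C1=CC(=O)C=C(C/C=C(\C)CCC=C(C)C)C1(OC)OC
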